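**Retrosynthetic overview**

1. Drimane numbering is used: ring A = C1–C5 and C10 (C3 carries OAc, C4 the gem-dimethyl group, C10 a methyl); ring B = C5–C10 (C6 ketone, C7=C8, methyl on C8); C11 = the OCH2 carbon on C9.
2. Last disconnection: the C6 carbonyl, from allylic oxidation next to the C7=C8 olefin of the 6-deoxo drim-7-ene.
3. Key disconnection: the C4–C5 bond of ring A and the C9–C10 bond of ring B, both made in one cationic cascade from a cyclopentane (C1, C2, C3, C4, C10) carrying a mesylate on exocyclic C5. C4 shifts from C10 to C5, which enlarges the five-membered ring to ring A, and the tertiary C10 cation then closes ring B onto the C8=C9 olefin.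
4. Enabling feature: C5 is a hydrogen-bearing carbon held between two quaternary carbons of ring A, C4 (gem-dimethyl) and C10 (methyl, ring fusion). The C4–C5 bond can therefore arise by a Wagner–Meerwein shift that leaves a tertiary cation at C10, and the C8 methyl makes the terminating cation tertiary and places the olefin at C7=C8.
5. Order of ring formation: coumarin and cyclopentane are bought (C3 set by desymmetrizing reduction of 2,2-dimethylcyclopentane-1,3-dione); the side chain is joined by enolate alkylation; ring A (by enlargement) and then ring B form in the key step.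

Key step: step 14

Remark on the chemistry: the configuration of the methyl-bearing quaternary ring carbon (future C10) in compounds 6 to 19 is drawn as the expected major epimer; it is erased when C10 becomes cationic in step 14, so it needs no control.

**Route**

Step 1
Reactants: 1 2,2-dimethylcyclopentane-1,3-dione
Product: 2 (3R)-3-hydroxy-2,2-dimethylcyclopentan-1-one
Conditions: (S)-Me-CBS oxazaborolidine (10 mol %), BH3·SMe2 (0.6 equiv), THF, −30 °C; MeOH, aq. work-up
Reagents that add atoms: none
Why: Corey–Bakshi–Shibata reduction of one of the two homotopic carbonyl groups, in which the quaternary C2 side acts as the large substituent, should give the (R)-carbinol that becomes C3 of the target, and the deficit of borane limits over-reduction to the diol.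

Step 2
Reactants: 2 (3R)-3-hydroxy-2,2-dimethylcyclopentan-1-one
Product: 3 (3R)-3-(tert-butyldimethylsilyloxy)-2,2-dimethylcyclopentan-1-one
Conditions: TBSCl, imidazole, DMF, rt
Reagents that add atoms: tert-butyldimethylsilyl chloride CC(C)(C)[Si](C)(C)Cl
Why: Standard silylation of the secondary alcohol, needed because the following steps use strong bases and organolithium reagents that an acetate would not survive.

Step 3
Reactants: 3 (3R)-3-(tert-butyldimethylsilyloxy)-2,2-dimethylcyclopentan-1-one
Product: 4 (3R)-3-(tert-butyldimethylsilyloxy)-2,2-dimethylcyclopentane-1-carbonitrile (both C1 epimers)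
Conditions: TosMIC, KOt-Bu, EtOH (1.5 equiv), DME, 0 → 40 °C
Reagents that add atoms: p-toluenesulfonylmethyl isocyanide Cc1ccc(cc1)S(=O)(=O)C[N+]#[C-]
Why: Van Leusen reductive cyanation turns the hindered, non-eliminable ketone directly into the one-carbon-homologated nitrile, and the new C–H centre needs no control because it is deprotonated in step 4.

Step 4
Reactants: 4 (3R)-3-(tert-butyldimethylsilyloxy)-2,2-dimethylcyclopentane-1-carbonitrile
Product: 6 (1S,3R)-3-(tert-butyldimethylsilyloxy)-1,2,2-trimethylcyclopentane-1-carbonitrile, via lithiated nitrile 5 (not isolated)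
Conditions: LiN(i-Pr)2 (LDA, source of the lithium in 5), THF, −78 °C; MeI, −78 → 0 °C
Reagents that add atoms: iodomethane CI
Why: Alkylation of the lithiated nitrile with iodomethane builds the quaternary carbon (future C10), with methyl expected to enter anti to the silyloxy group, although either configuration serves because this carbon becomes a planar cation in step 14.

Step 5
Reactants: 6 (1S,3R)-3-(tert-butyldimethylsilyloxy)-1,2,2-trimethylcyclopentane-1-carbonitrile
Product: 8 1-[(1S,3R)-3-(tert-butyldimethylsilyloxy)-1,2,2-trimethylcyclopentyl]ethan-1-one, via N-lithio ketimine 7 (not isolated)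
Conditions: MeLi, Et2O, 0 °C → rt; aq. AcOH/NaOAc, THF, rt
Reagents that add atoms: methyllithium [Li]C; water O
Why: Addition of methyllithium to the non-enolizable tertiary nitrile stops at the N-lithio ketimine, whose mild acidic hydrolysis should give the methyl ketone without loss of the silyl ether.

Step 6
Reactants: 9 umbelliferone (7-hydroxy-2H-chromen-2-one); 10 prenyl bromide (1-bromo-3-methylbut-2-ene)
Product: 11 7-[(3-methylbut-2-en-1-yl)oxy]-2H-chromen-2-one
Conditions: K2CO3, acetone, reflux
Reagents that add atoms: none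
Why: Williamson etherification of the acidic phenol with a primary allylic bromide under mild carbonate conditions.

Step 7
Reactants: 11 7-[(3-methylbut-2-en-1-yl)oxy]-2H-chromen-2-one
Product: 12 7-{[(2E)-4-hydroxy-3-methylbut-2-en-1-yl]oxy}-2H-chromen-2-one
Conditions: SeO2 (cat.), t-BuOOH, CH2Cl2, rt
Reagents that add atoms: tert-butyl hydroperoxide CC(C)(C)OO (oxygen relayed through the SeO2 catalyst, O=[Se]=O)
Why: Selenium dioxide allylic oxidation (ene reaction, then [2,3]-sigmatropic shift) attacks the methyl group trans to the CH2OAr chain of the trisubstituted olefin and so fixes the E geometry that later controls C9.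

Step 8
Reactants: 12 7-{[(2E)-4-hydroxy-3-methylbut-2-en-1-yl]oxy}-2H-chromen-2-one
Product: 13 7-{[(2E)-4-bromo-3-methylbut-2-en-1-yl]oxy}-2H-chromen-2-one
Conditions: PBr3, Et2O, −10 °C
Reagents that add atoms: phosphorus tribromide BrP(Br)Br
Why: Conversion of the primary allylic alcohol into the bromide with PBr3 at low temperature should proceed without allylic transposition or loss of olefin geometry.

Step 9
Reactants: 8 1-[(1S,3R)-3-(tert-butyldimethylsilyloxy)-1,2,2-trimethylcyclopentyl]ethan-1-one; 13 7-{[(2E)-4-bromo-3-methylbut-2-en-1-yl]oxy}-2H-chromen-2-one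
Product: 15 7-{[(2E)-6-[(1S,3R)-3-(tert-butyldimethylsilyloxy)-1,2,2-trimethylcyclopentyl]-3-methyl-6-oxohex-2-en-1-yl]oxy}-2H-chromen-2-one, via lithium enolate 14 (not isolated)
Conditions: LiN(i-Pr)2 (LDA, source of the lithium in 14), THF, −78 °C; 13, DMPU, −78 → −30 °C
Reagents that add atoms: none
Why: Kinetic enolate alkylation in which the ketone can enolize only toward its methyl group (the other side is quaternary) and the reactive primary allylic bromide should be displaced in SN2 fashion faster than the enolate adds to the coumarin, forming the C6–C7 bond.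

Step 10
Reactants: 15 7-{[(2E)-6-[(1S,3R)-3-(tert-butyldimethylsilyloxy)-1,2,2-trimethylcyclopentyl]-3-methyl-6-oxohex-2-en-1-yl]oxy}-2H-chromen-2-one
Product: 16 7-{[(2E)-6-[(1S,3R)-3-hydroxy-1,2,2-trimethylcyclopentyl]-3-methyl-6-oxohex-2-en-1-yl]oxy}-2H-chromen-2-one
Conditions: HF·pyridine, pyridine, THF, 0 °C → rt
Reagents that add atoms: none
Why: Fluoride-mediated desilylation buffered with pyridine should leave the allyl aryl ether, the lactone and the ketone intact.

Step 11
Reactants: 16 7-{[(2E)-6-[(1S,3R)-3-hydroxy-1,2,2-trimethylcyclopentyl]-3-methyl-6-oxohex-2-en-1-yl]oxy}-2H-chromen-2-one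
Product: 17 (1R,3S)-2,2,3-trimethyl-3-{(4E)-4-methyl-6-[(2-oxo-2H-chromen-7-yl)oxy]hex-4-enoyl}cyclopentyl acetate
Conditions: Ac2O, pyridine, DMAP (cat.), CH2Cl2, rt
Reagents that add atoms: acetic anhydride CC(=O)OC(C)=O
Why: DMAP-catalysed acylation of the only free hydroxyl installs the acetate of the target before the cationic step.

Step 12
Reactants: 17 (1R,3S)-2,2,3-trimethyl-3-{(4E)-4-methyl-6-[(2-oxo-2H-chromen-7-yl)oxy]hex-4-enoyl}cyclopentyl acetate
Product: 18 (1R,3S)-3-{(1R,4E)-1-hydroxy-4-methyl-6-[(2-oxo-2H-chromen-7-yl)oxy]hex-4-en-1-yl}-2,2,3-trimethylcyclopentyl acetate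
Conditions: (S)-Me-CBS oxazaborolidine (20 mol %), BH3·SMe2 (0.7 equiv, slow addition), toluene, −20 °C; MeOH
Reagents that add atoms: none
Why: Corey–Bakshi–Shibata reduction in which the tertiary-alkyl side is the large and the CH2 chain the small substituent should give the (R)-carbinol at C5 by catalyst control, independent of the remote ring stereocentres.

Step 13
Reactants: 18 (1R,3S)-3-{(1R,4E)-1-hydroxy-4-methyl-6-[(2-oxo-2H-chromen-7-yl)oxy]hex-4-en-1-yl}-2,2,3-trimethylcyclopentyl acetate
Product: 19 (1R,3S)-3-{(1R,4E)-1-(methanesulfonyloxy)-4-methyl-6-[(2-oxo-2H-chromen-7-yl)oxy]hex-4-en-1-yl}-2,2,3-trimethylcyclopentyl acetate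
Conditions: MsCl, Et3N, CH2Cl2, −10 °C; used without delay
Reagents that add atoms: methanesulfonyl chloride CS(=O)(=O)Cl
Why: Mesylation through sulfene tolerates the strongly hindered secondary alcohol and retains its configuration, giving the leaving group for the cascade.

Step 14
Reactants: 19 (1R,3S)-3-{(1R,4E)-1-(methanesulfonyloxy)-4-methyl-6-[(2-oxo-2H-chromen-7-yl)oxy]hex-4-en-1-yl}-2,2,3-trimethylcyclopentyl acetate
Product: 22 (3R,5S,9R,10R)-3-acetoxy-11-[(2-oxo-2H-chromen-7-yl)oxy]drim-7-ene, via ring-enlarged C10 cation 20 (not isolated), via bicyclic C8 cation 21 (not isolated)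
Conditions: (CF3)2CHOH (HFIP), 2,6-di-tert-butyl-4-methylpyridine, 0 °C → rt
Reagents that add atoms: none
Why: Proposed new method: ionization of the neopentyl-type secondary mesylate in the ionizing, non-nucleophilic solvent is assisted by the anti-periplanar C4–C10 bond, so C4 migrates from C10 to C5 with inversion at C5 (Wagner–Meerwein shift), which enlarges the cyclopentane (C1, C2, C3, C4, C10) to the six-membered ring A and leaves the tertiary C10 cation 20; this cation is trapped by the C8=C9 olefin through a chair-like transition state to give the C9–C10 bond, ring B and the tertiary C8 cation 21, which loses H7 to the hindered base. The closest known reaction types are the solvolytic ring enlargement of (1-methylcyclopentyl)carbinyl sulfonates to 1-methylcyclohexyl cations and the acid-mediated ring closure of monocyclofarnesyl-type C10 cations to drim-7-enes; their coupling in one cascade on this substrate is the untested part. Ring A closes by a 1,2-alkyl shift (five- to six-membered ring enlargement) and ring B by a 6-endo-trig cation–olefin cyclization. C5 is controlled by the carbinol centre set in step 12 (anti migration, inversion), which places the C5 side chain cis to the C3 acetate and equatorial; C10 is controlled by equatorial attack of the olefin on the chair of ring A, which gives the trans ring fusion; C9 is controlled by the E geometry of the olefin, which puts C11 equatorial and cis to the C10 methyl. The step needs migration of C4 in preference to C1 or the methyl group, which the higher substitution of C4 and the release of ring strain should secure, and ring closure faster than proton loss from 20, which the poorly basic medium and the intramolecular chair geometry should secure; the configuration at the old quaternary carbon plays no role because C10 becomes planar.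

Step 15
Reactants: 22 (3R,5S,9R,10R)-3-acetoxy-11-[(2-oxo-2H-chromen-7-yl)oxy]drim-7-ene
Product: 23 (3R,5S,9R,10S)-3-acetoxy-6-oxo-11-[(2-oxo-2H-chromen-7-yl)oxy]drim-7-ene (CNP0363962.1)
Conditions: Na2CrO4, NaOAc, AcOH/Ac2O, 40 °C
Reagents that add atoms: sodium chromate [Na+].[Na+].[O-][Cr](=O)(=O)[O-]
Why: Allylic oxidation by hexavalent chromium of the ring CH2 next to the CH end of a trisubstituted cyclohexene, the same regiochemistry as the conversion of steroidal 5-enes into 5-en-7-ones, should give the conjugated enone without touching C9, whose configuration is retained.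

**Compound list**

1 | 2,2-dimethylcyclopentane-1,3-dione | CC1(C)C(=O)CCC1=O | starting material
2 | (3R)-3-hydroxy-2,2-dimethylcyclopentan-1-one | O[C@@H]1CCC(=O)C1(C)C | intermediate
3 | (3R)-3-(tert-butyldimethylsilyloxy)-2,2-dimethylcyclopentan-1-one | CC(C)(C)[Si](C)(C)O[C@@H]1CCC(=O)C1(C)C | intermediate
4 | (3R)-3-(tert-butyldimethylsilyloxy)-2,2-dimethylcyclopentane-1-carbonitrile, both C1 epimers | CC(C)(C)[Si](C)(C)O[C@@H]1CCC(C#N)C1(C)C | intermediate
5 | lithiated nitrile (N-lithio keteniminate of 4), not isolated | CC(C)(C)[Si](C)(C)O[C@@H]1CCC(=C=N[Li])C1(C)C | intermediate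
6 | (1S,3R)-3-(tert-butyldimethylsilyloxy)-1,2,2-trimethylcyclopentane-1-carbonitrile (methyl trans to the silyloxy group) | CC(C)(C)[Si](C)(C)O[C@@H]1CC[C@](C)(C#N)C1(C)C | intermediate
7 | N-lithio ketimine from 6 and methyllithium, not isolated | CC(C)(C)[Si](C)(C)O[C@@H]1CC[C@](C)(C(C)=N[Li])C1(C)C | intermediate
8 | 1-[(1S,3R)-3-(tert-butyldimethylsilyloxy)-1,2,2-trimethylcyclopentyl]ethan-1-one | CC(C)(C)[Si](C)(C)O[C@@H]1CC[C@](C)(C(C)=O)C1(C)C | intermediate
9 | umbelliferone (7-hydroxy-2H-chromen-2-one) | Oc1ccc2ccc(=O)oc2c1 | starting material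
10 | prenyl bromide (1-bromo-3-methylbut-2-ene) | CC(C)=CCBr | starting material
11 | 7-[(3-methylbut-2-en-1-yl)oxy]-2H-chromen-2-one | CC(C)=CCOc1ccc2ccc(=O)oc2c1 | intermediate
12 | 7-{[(2E)-4-hydroxy-3-methylbut-2-en-1-yl]oxy}-2H-chromen-2-one | OC/C(C)=C/COc1ccc2ccc(=O)oc2c1 | intermediate
13 | 7-{[(2E)-4-bromo-3-methylbut-2-en-1-yl]oxy}-2H-chromen-2-one | BrC/C(C)=C/COc1ccc2ccc(=O)oc2c1 | intermediate
14 | lithium enolate of 8, not isolated | CC(C)(C)[Si](C)(C)O[C@@H]1CC[C@](C)(C(=C)O[Li])C1(C)C | intermediate
15 | 7-{[(2E)-6-[(1S,3R)-3-(tert-butyldimethylsilyloxy)-1,2,2-trimethylcyclopentyl]-3-methyl-6-oxohex-2-en-1-yl]oxy}-2H-chromen-2-one | CC(C)(C)[Si](C)(C)O[C@@H]1CC[C@](C)(C(=O)CC/C(C)=C/COc2ccc3ccc(=O)oc3c2)C1(C)C | intermediate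
16 | 7-{[(2E)-6-[(1S,3R)-3-hydroxy-1,2,2-trimethylcyclopentyl]-3-methyl-6-oxohex-2-en-1-yl]oxy}-2H-chromen-2-one | O[C@@H]1CC[C@](C)(C(=O)CC/C(C)=C/COc2ccc3ccc(=O)oc3c2)C1(C)C | intermediate
17 | (1R,3S)-2,2,3-trimethyl-3-{(4E)-4-methyl-6-[(2-oxo-2H-chromen-7-yl)oxy]hex-4-enoyl}cyclopentyl acetate | CC(=O)O[C@@H]1CC[C@](C)(C(=O)CC/C(C)=C/COc2ccc3ccc(=O)oc3c2)C1(C)C | intermediate
18 | (1R,3S)-3-{(1R,4E)-1-hydroxy-4-methyl-6-[(2-oxo-2H-chromen-7-yl)oxy]hex-4-en-1-yl}-2,2,3-trimethylcyclopentyl acetate | CC(=O)O[C@@H]1CC[C@](C)([C@H](O)CC/C(C)=C/COc2ccc3ccc(=O)oc3c2)C1(C)C | intermediate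
19 | (1R,3S)-3-{(1R,4E)-1-(methanesulfonyloxy)-4-methyl-6-[(2-oxo-2H-chromen-7-yl)oxy]hex-4-en-1-yl}-2,2,3-trimethylcyclopentyl acetate | CC(=O)O[C@@H]1CC[C@](C)([C@H](OS(C)(=O)=O)CC/C(C)=C/COc2ccc3ccc(=O)oc3c2)C1(C)C | intermediate
20 | ring-enlarged monocyclic tertiary C10 cation (ring A formed, side chain on C5), methanesulfonate ion pair, not isolated | CC(=O)O[C@@H]1CC[C+](C)[C@H](CC/C(C)=C/COc2ccc3ccc(=O)oc3c2)C1(C)C.CS(=O)(=O)[O-] | intermediate
21 | bicyclic tertiary C8 cation (rings A and B formed), methanesulfonate ion pair, not isolated | CC(=O)O[C@@H]1CC[C@@]2(C)[C@H](COc3ccc4ccc(=O)oc4c3)[C+](C)CC[C@@H]2C1(C)C.CS(=O)(=O)[O-] | intermediate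
22 | (3R,5S,9R,10R)-3-acetoxy-11-[(2-oxo-2H-chromen-7-yl)oxy]drim-7-ene | CC(=O)O[C@@H]1CC[C@@]2(C)[C@H](COc3ccc4ccc(=O)oc4c3)C(C)=CC[C@@H]2C1(C)C | intermediate
23 | (3R,5S,9R,10S)-3-acetoxy-6-oxo-11-[(2-oxo-2H-chromen-7-yl)oxy]drim-7-ene (CNP0363962.1) | CC(=O)O[C@@H]1CC[C@@]2(C)[C@H](COc3ccc4ccc(=O)oc4c3)C(C)=CC(=O)[C@@H]2C1(C)C | target

**Step count and risks**

Total steps: 15. Longest linear sequence: 12 steps (steps 1, 2, 3, 4, 5, 9, 10, 11, 12, 13, 14, 15).

Steps most likely to fail:

1. Step 14 (carries the label "Proposed new method:"). The cascade may be interrupted after the ring enlargement by proton loss from cation 20 (monocyclic olefins), a wrong ring bond (C1 or the methyl group) may migrate, or the olefin may attack C10 with poor facial selectivity. Fallback with known chemistry, setting out from 19 and coming back at 22: the cascade is split into two operations of established type. Solvolysis of mesylate 19 in buffered aqueous acetone (CaCO3, 50 °C), the classical ring enlargement of a (1-methylcyclopentyl)carbinyl sulfonate, should give the ring-enlarged tertiary alcohol F1 together with its dehydration olefins. The whole monocyclic fraction is then cyclized with ClSO3H in 2-nitropropane at −78 °C, the established protic superacid ring closure of monocyclic farnesyl-type substrates, in which reversible protonation returns every monocyclic isomer to the C10 cation and drives it to 22.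

2. Step 15. The oxidation may lose site selectivity (attack at the C9 hydrogen or at the methyl on C8) or over-oxidize. Fallback, setting out from 22 and coming back at 23: the olefin is functionalized and the oxygen transposed instead of oxidizing a C–H bond. Hydroxyselenation (PhSeCl, H2O/MeCN) should add selenium to C7 from the face opposite the C10 methyl and water to the tertiary C8, giving the hydroxy selenide F2. Oxidation with H2O2/pyridine gives the selenoxide F3, whose syn elimination toward C6 gives the tertiary allylic alcohol F4 (drim-6-en-8-ol). Pyridinium chlorochromate, C5H5NH[CrO3Cl], in CH2Cl2 then effects the Babler–Dauben oxidative 1,3-transposition to the C6 ketone with the C7=C8 olefin, which is 23.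

3. Step 12. Reduction of the very hindered ketone may be slow, so that hydroboration of the olefin competes, or facial selectivity may be poor. Fallback, setting out from 17 and coming back at 18: catalyst control is given up. NaBH4 in MeOH at 0 °C reduces 17 to both C5 epimers, 18 and the (1S)-carbinol F5, which are diastereomers and are separated by chromatography. F5 is oxidized back to 17 with Dess–Martin periodinane and recycled.

**Further compounds**

F1 | step 14 | ring-enlarged tertiary alcohol (hydroxyl and methyl on C10, either C10 epimer; C3 and C5 as in 22; side chain on C5) | CC(=O)O[C@@H]1CCC(C)(O)[C@H](CC/C(C)=C/COc2ccc3ccc(=O)oc3c2)C1(C)C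
F2 | step 15 | hydroxy selenide of 22 (PhSe on C7 trans to the C10 methyl, OH on C8 cis to the C10 methyl) | CC(=O)O[C@@H]1CC[C@@]2(C)[C@H](COc3ccc4ccc(=O)oc4c3)[C@](C)(O)[C@@H]([Se]c5ccccc5)C[C@@H]2C1(C)C
F3 | step 15 | selenoxide of F2 (not isolated) | CC(=O)O[C@@H]1CC[C@@]2(C)[C@H](COc3ccc4ccc(=O)oc4c3)[C@](C)(O)[C@@H]([Se](=O)c5ccccc5)C[C@@H]2C1(C)C
F4 | step 15 | tertiary allylic alcohol, 3-acetoxy-11-(coumarin-7-yloxy)drim-6-en-8-ol (OH cis to the C10 methyl) | CC(=O)O[C@@H]1CC[C@@]2(C)[C@H](COc3ccc4ccc(=O)oc4c3)[C@](C)(O)C=C[C@@H]2C1(C)C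
F5 | step 12 | C5 epimer of 18, the (1S)-carbinol | CC(=O)O[C@@H]1CC[C@](C)([C@@H](O)CC/C(C)=C/COc2ccc3ccc(=O)oc3c2)C1(C)C
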